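The route rests on cutting the dioxane ring (ring C) of the 2,3-dihydro-1,4-benzodioxine core at C2–C3 and O1–C8a. Both C2 and C3 carry oxygen and so have like polarity. C3 is also benzylic, which allows polarity reversal by α-lithiation. C8a lies between the oxygenated carbons C4a and C8 of ring A, where a fluorine has no ortho hydrogen. In one operation the lithiated benzyl 2-fluoroaryl ether adds to (S)-glyceraldehyde acetonide (C2–C3), and the resulting alkoxide displaces fluoride (O1–C8a). This closes ring C and sets both stereocentres. The precursor is an achiral, open benzyl aryl ether. The stilbene arm is added later by C–H borylation and Suzuki–Miyaura coupling.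

Key step: step 4

Remark (numbering): O1, C2 (bears the CH2OH carbon), C3 (bears the syringyl ring), O4, C4a, C5, C6 (bears the styryl arm), C7, C8 (bears the free OH), C8a. Ring A is the fused arene, ring B the resorcinol ring, ring C the dioxane ring.
Assumption: (S)-glyceraldehyde acetonide 6 is taken as a commercial chiral-pool aldehyde and is used freshly distilled.

Step 1
Reactants: 1 4-(hydroxymethyl)-2,6-dimethoxyphenol (syringyl alcohol)
Product: 2 [3,5-dimethoxy-4-(methoxymethoxy)phenyl]methanol
Conditions: MOMCl (1.1 equiv), K2CO3, acetone, 0 °C to rt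
Reagents that add atoms: chloromethyl methyl ether (MOMCl), COCCl
Why: Williamson-type O-alkylation in which K2CO3 deprotonates only the phenol, so the phenoxide is alkylated chemoselectively and the benzylic alcohol stays free.

Step 2
Reactants: 3 2-fluorobenzene-1,3-diol (2-fluororesorcinol)
Product: 4 2-fluoro-3-(methoxymethoxy)phenol
Conditions: MOMCl (1.0 equiv), K2CO3, acetone, 0 °C to rt; chromatography
Reagents that add atoms: chloromethyl methyl ether (MOMCl), COCCl
Why: Statistical Williamson-type mono-O-alkylation of a symmetric diol with one equivalent of electrophile, the mono-ether being separated from bis-ether and recovered 3.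

Step 3
Reactants: 2 [3,5-dimethoxy-4-(methoxymethoxy)phenyl]methanol; 4 2-fluoro-3-(methoxymethoxy)phenol
Product: 5 2-fluoro-1-(methoxymethoxy)-3-{[3,5-dimethoxy-4-(methoxymethoxy)phenyl]methoxy}benzene
Conditions: PPh3, DIAD, THF, 0 °C to rt
Reagents that add atoms: none
Why: Mitsunobu etherification of a primary benzylic alcohol with an acidic ortho-fluorophenol builds the C3–O4–C4a link under neutral conditions that spare both MOM ethers.

Step 4
Reactants: 5 2-fluoro-1-(methoxymethoxy)-3-{[3,5-dimethoxy-4-(methoxymethoxy)phenyl]methoxy}benzene; 6 (4S)-2,2-dimethyl-1,3-dioxolane-4-carbaldehyde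
Product: 9 (2R,3S)-2-[(4S)-2,2-dimethyl-1,3-dioxolan-4-yl]-3-[3,5-dimethoxy-4-(methoxymethoxy)phenyl]-8-(methoxymethoxy)-2,3-dihydro-1,4-benzodioxine (2,3-trans), via α-lithiated ether 7 (not isolated), via lithium alkoxide adduct 8 (not isolated)
Conditions: t-BuLi (1.1 equiv), THF, −78 °C; then 6, −78 °C; then KOt-Bu (1.2 equiv), DMPU, −78 to 65 °C; chromatography
Reagents that add atoms: none
Why: t-BuLi removes one benzylic α-oxy proton of 5 (7 resists Wittig rearrangement at −78 °C), the umpoled C3 attacks the aldehyde carbon of 6 to make C2–C3, and after lithium–potassium exchange and warming the alkoxide oxygen of 8 displaces fluoride at C8a by addition–elimination to make O1–C8a. The closest known reaction types are the carbonyl addition of α-lithiated aryl benzyl ethers and tandem carbonyl-addition/SNAr annulations of ortho-fluoroaryl substrates. Ring C, the only ring formed, closes by 6-exo-trig attack of O1 on the C–F carbon through a Meisenheimer-type transition state, with retention at C2 and C3. C2 is set by the dioxolane stereocentre of 6 under the polar Felkin–Anh model (attack anti to the C–O bond gives the anti relation of O1 to the dioxolane oxygen), and because this centre makes every isomer a diastereomer, a C2 epimer is removed by chromatography instead of eroding enantiopurity. C3 comes from a configurationally labile benzyllithium, for which a lithium-bridged staggered approach (O1 gauche to O4, syringyl group anti to the dioxolanyl group) leads to the threo adduct and hence the trans ring, but only a modest preference is expected, so trans-9 is separated from its cis epimer. The step needs benzylic rather than ring lithiation (secured by the doubly activated OCH2Ar protons and the low temperature), attack at C8a rather than Smiles-type ipso attack at C4a (fluoride is the only good nucleofuge, inductively activated by both flanking oxygens), and no aryne formation (C8a has no ortho hydrogen).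

Step 5
Reactants: 9 (2R,3S)-2-[(4S)-2,2-dimethyl-1,3-dioxolan-4-yl]-3-[3,5-dimethoxy-4-(methoxymethoxy)phenyl]-8-(methoxymethoxy)-2,3-dihydro-1,4-benzodioxine
Product: 11 {(2S,3S)-3-[3,5-dimethoxy-4-(methoxymethoxy)phenyl]-8-(methoxymethoxy)-2,3-dihydro-1,4-benzodioxin-2-yl}methanol, via α-aryloxy aldehyde 10 (not isolated)
Conditions: H5IO6, EtOAc, 0 °C to rt; aqueous NaHCO3 wash; then NaBH4, MeOH/THF, 0 °C
Reagents that add atoms: none
Why: Periodic acid hydrolyses the terminal acetonide and performs the glycol cleavage in one pot, and immediate borohydride reduction of the sensitive aldehyde 10 keeps C2 intact while the controlling stereocentre is excised.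

Step 6
Reactants: 11 {(2S,3S)-3-[3,5-dimethoxy-4-(methoxymethoxy)phenyl]-8-(methoxymethoxy)-2,3-dihydro-1,4-benzodioxin-2-yl}methanol
Product: 12 {(2S,3S)-3-[3,5-dimethoxy-4-(methoxymethoxy)phenyl]-8-(methoxymethoxy)-6-(4,4,5,5-tetramethyl-1,3,2-dioxaborolan-2-yl)-2,3-dihydro-1,4-benzodioxin-2-yl}methanol
Conditions: [Ir(OMe)(cod)]2 (cat.), 4,4'-di-tert-butyl-2,2'-bipyridine (cat.), B2pin2 (2 equiv), THF, 70 °C; MeOH work-up
Reagents that add atoms: bis(pinacolato)diboron (B2pin2), CC1(C)OB(OC1(C)C)B1OC(C)(C)C(C)(C)O1
Why: Sterically governed iridium-catalysed aromatic C–H borylation should pick C6–H, the only arene C–H in 11 without an ortho substituent, while the alcohol is only transiently O-borylated and is released on work-up.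

Step 7
Reactants: 13 3,5-dihydroxybenzaldehyde
Product: 14 3,5-bis(methoxymethoxy)benzaldehyde
Conditions: MOMCl (2.5 equiv), K2CO3, acetone, 0 °C to rt
Reagents that add atoms: chloromethyl methyl ether (MOMCl), COCCl
Why: Double Williamson-type O-alkylation of both phenols gives the acid-labile protection shared with the other fragment.

Step 8
Reactants: 14 3,5-bis(methoxymethoxy)benzaldehyde
Product: 15 1-[(E)-2-iodoethenyl]-3,5-bis(methoxymethoxy)benzene
Conditions: CrCl2 (6 equiv), CHI3 (2 equiv), THF, 0 °C to rt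
Reagents that add atoms: iodoform (CHI3), IC(I)I
Why: Takai olefination through a geminal dichromium reagent converts aromatic aldehydes into (E)-vinyl iodides, the E geometry resulting from anti elimination out of the less crowded adduct.

Step 9
Reactants: 12 the C6 pinacol boronate; 15 1-[(E)-2-iodoethenyl]-3,5-bis(methoxymethoxy)benzene
Product: 16 {(2S,3S)-6-{(E)-2-[3,5-bis(methoxymethoxy)phenyl]ethenyl}-3-[3,5-dimethoxy-4-(methoxymethoxy)phenyl]-8-(methoxymethoxy)-2,3-dihydro-1,4-benzodioxin-2-yl}methanol
Conditions: PdCl2(dppf) (cat.), K2CO3, 1,4-dioxane/H2O, 70 °C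
Reagents that add atoms: none
Why: Suzuki–Miyaura coupling of an aryl boronate with a vinyl iodide proceeds with retention of alkene geometry, tolerates the free alcohol and touches neither stereocentre.

Step 10
Reactants: 16 the tetra-MOM-protected stilbenolignan
Product: 17 5-{(E)-2-[(2S,3S)-8-hydroxy-3-(4-hydroxy-3,5-dimethoxyphenyl)-2-(hydroxymethyl)-2,3-dihydro-1,4-benzodioxin-6-yl]ethenyl}benzene-1,3-diol (target)
Conditions: HCl (about 1 M in MeOH), THF, 0 to 40 °C
Reagents that add atoms: none
Why: Acid-catalysed acetal exchange removes all four aryl MOM ethers at once, the cyclic benzodioxane ether is stable to dilute acid, and the trans arrangement is also the thermodynamic one, so C3 has no drive to drift.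

Compound list
1 | 4-(hydroxymethyl)-2,6-dimethoxyphenol | COc1cc(CO)cc(OC)c1O | starting material
2 | [3,5-dimethoxy-4-(methoxymethoxy)phenyl]methanol | COCOc1c(OC)cc(CO)cc1OC | intermediate
3 | 2-fluorobenzene-1,3-diol | Oc1cccc(O)c1F | starting material
4 | 2-fluoro-3-(methoxymethoxy)phenol | COCOc1cccc(O)c1F | intermediate
5 | 2-fluoro-1-(methoxymethoxy)-3-{[3,5-dimethoxy-4-(methoxymethoxy)phenyl]methoxy}benzene | COCOc1cccc(OCc2cc(OC)c(OCOC)c(OC)c2)c1F | intermediate
6 | (4S)-2,2-dimethyl-1,3-dioxolane-4-carbaldehyde | O=C[C@@H]1COC(C)(C)O1 | starting material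
7 | α-lithiated ether of 5 (configurationally labile) | [Li]C(Oc1cccc(OCOC)c1F)c1cc(OC)c(OCOC)c(OC)c1 | intermediate
8 | lithium (1R,2S)-1-[(4S)-2,2-dimethyl-1,3-dioxolan-4-yl]-2-[2-fluoro-3-(methoxymethoxy)phenoxy]-2-[3,5-dimethoxy-4-(methoxymethoxy)phenyl]ethan-1-olate | COCOc1cccc(O[C@@H](c2cc(OC)c(OCOC)c(OC)c2)[C@@H]([O-])[C@@H]3COC(C)(C)O3)c1F.[Li+] | intermediate
9 | (2R,3S)-2-[(4S)-2,2-dimethyl-1,3-dioxolan-4-yl]-3-[3,5-dimethoxy-4-(methoxymethoxy)phenyl]-8-(methoxymethoxy)-2,3-dihydro-1,4-benzodioxine | COCOc1c(OC)cc([C@@H]2Oc3cccc(OCOC)c3O[C@H]2[C@@H]4COC(C)(C)O4)cc1OC | intermediate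
10 | (2R,3S)-3-[3,5-dimethoxy-4-(methoxymethoxy)phenyl]-8-(methoxymethoxy)-2,3-dihydro-1,4-benzodioxine-2-carbaldehyde | COCOc1c(OC)cc([C@@H]2Oc3cccc(OCOC)c3O[C@H]2C=O)cc1OC | intermediate
11 | {(2S,3S)-3-[3,5-dimethoxy-4-(methoxymethoxy)phenyl]-8-(methoxymethoxy)-2,3-dihydro-1,4-benzodioxin-2-yl}methanol | COCOc1c(OC)cc([C@@H]2Oc3cccc(OCOC)c3O[C@H]2CO)cc1OC | intermediate
12 | {(2S,3S)-3-[3,5-dimethoxy-4-(methoxymethoxy)phenyl]-8-(methoxymethoxy)-6-(4,4,5,5-tetramethyl-1,3,2-dioxaborolan-2-yl)-2,3-dihydro-1,4-benzodioxin-2-yl}methanol | COCOc1c(OC)cc([C@@H]2Oc3cc(B4OC(C)(C)C(C)(C)O4)cc(OCOC)c3O[C@H]2CO)cc1OC | intermediate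
13 | 3,5-dihydroxybenzaldehyde | O=Cc1cc(O)cc(O)c1 | starting material
14 | 3,5-bis(methoxymethoxy)benzaldehyde | COCOc1cc(C=O)cc(OCOC)c1 | intermediate
15 | 1-[(E)-2-iodoethenyl]-3,5-bis(methoxymethoxy)benzene | COCOc1cc(/C=C/I)cc(OCOC)c1 | intermediate
16 | {(2S,3S)-6-{(E)-2-[3,5-bis(methoxymethoxy)phenyl]ethenyl}-3-[3,5-dimethoxy-4-(methoxymethoxy)phenyl]-8-(methoxymethoxy)-2,3-dihydro-1,4-benzodioxin-2-yl}methanol | COCOc1c(OC)cc([C@@H]2Oc3cc(/C=C/c4cc(OCOC)cc(OCOC)c4)cc(OCOC)c3O[C@H]2CO)cc1OC | intermediate
17 | 5-{(E)-2-[(2S,3S)-8-hydroxy-3-(4-hydroxy-3,5-dimethoxyphenyl)-2-(hydroxymethyl)-2,3-dihydro-1,4-benzodioxin-6-yl]ethenyl}benzene-1,3-diol | COc1cc([C@@H]2Oc3cc(/C=C/c4cc(O)cc(O)c4)cc(O)c3O[C@H]2CO)cc(OC)c1O | target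

Total step count: 10. Longest linear sequence: 7 (steps 1, 3, 4, 5, 6, 9, 10).

Steps most likely to fail

Step 4. The very reactive organolithium may show poor facial selectivity towards 6. The unactivated fluoride may also be displaced slowly, so that material decays under base during the heating. The fallback makes the two bonds in two separate operations with a different organometal. It sets out from 5. Lithiation as in step 4 gives 7, which is transmetalated with ClTi(OiPr)3 at −78 °C to the triisopropoxytitanium reagent F1. This non-chelating, less basic reagent should add to 6 with higher Felkin–Anh selectivity. After aqueous work-up and chromatography it should give the open-chain fluoro alcohol F2 as one diastereomer. A separate intramolecular SNAr closure of F2 with KN(SiMe3)2 and 18-crown-6 in DMF at 80 °C comes back to the route at 9.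

Step 5. At the aldehyde stage C2 may epimerise or O4 may be lost by β-elimination, and the acidic periodate may strip MOM groups. The fallback excises no carbon and obtains the enantiomer by resolution. It sets out from 5. The annulation of step 4 is run with commercial (tert-butyldimethylsilyloxy)acetaldehyde in place of 6. After removal of the cis isomer this should give the racemic trans silyl ether F3. Bu4NF in THF then gives the racemic alcohol F4. Lipase-catalysed kinetic resolution (Burkholderia cepacia lipase, vinyl acetate, MTBE) is taken to acetylate the (2R,3R)-enantiomer to the acetate F5. The unreacted (2S,3S)-alcohol is separated, and the route is rejoined at 11.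

Step 10. While four MOM groups are removed, acid may ionise the benzylic C3–O4 bond or oligomerise the electron-rich stilbene. The fallback moves the acid step ahead of the coupling, so that no stilbene meets acid. It sets out from 12 and 15. HCl in MeOH converts 12 into the free-phenol boronate F6 and converts 15 into (E)-5-(2-iodoethenyl)benzene-1,3-diol F7. Suzuki–Miyaura coupling of F6 with F7 (PdCl2(dppf), excess K2CO3, degassed 1,4-dioxane/H2O) tolerates free phenols and comes back to the route at 17.

Further compounds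
F1 | step 4 | {[2-fluoro-3-(methoxymethoxy)phenoxy][3,5-dimethoxy-4-(methoxymethoxy)phenyl]methyl}tri(propan-2-yloxy)titanium | CC(C)O[Ti](OC(C)C)(OC(C)C)C(Oc1cccc(OCOC)c1F)c1cc(OC)c(OCOC)c(OC)c1
F2 | step 4 | (1R,2S)-1-[(4S)-2,2-dimethyl-1,3-dioxolan-4-yl]-2-[2-fluoro-3-(methoxymethoxy)phenoxy]-2-[3,5-dimethoxy-4-(methoxymethoxy)phenyl]ethan-1-ol | COCOc1cccc(O[C@@H](c2cc(OC)c(OCOC)c(OC)c2)[C@@H](O)[C@@H]3COC(C)(C)O3)c1F
F3 | step 5 | racemic trans tert-butyldimethylsilyl ether of 11 (both enantiomers written) | COCOc1c(OC)cc([C@@H]2Oc3cccc(OCOC)c3O[C@H]2CO[Si](C)(C)C(C)(C)C)cc1OC.COCOc1c(OC)cc([C@H]2Oc3cccc(OCOC)c3O[C@@H]2CO[Si](C)(C)C(C)(C)C)cc1OC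
F4 | step 5 | racemic trans alcohol (11 together with its enantiomer) | COCOc1c(OC)cc([C@@H]2Oc3cccc(OCOC)c3O[C@H]2CO)cc1OC.COCOc1c(OC)cc([C@H]2Oc3cccc(OCOC)c3O[C@@H]2CO)cc1OC
F5 | step 5 | {(2R,3R)-3-[3,5-dimethoxy-4-(methoxymethoxy)phenyl]-8-(methoxymethoxy)-2,3-dihydro-1,4-benzodioxin-2-yl}methyl acetate | COCOc1c(OC)cc([C@H]2Oc3cccc(OCOC)c3O[C@@H]2COC(C)=O)cc1OC
F6 | step 10 | (2S,3S)-3-(4-hydroxy-3,5-dimethoxyphenyl)-2-(hydroxymethyl)-6-(4,4,5,5-tetramethyl-1,3,2-dioxaborolan-2-yl)-2,3-dihydro-1,4-benzodioxin-8-ol | COc1cc([C@@H]2Oc3cc(B4OC(C)(C)C(C)(C)O4)cc(O)c3O[C@H]2CO)cc(OC)c1O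
F7 | step 10 | (E)-5-(2-iodoethenyl)benzene-1,3-diol | Oc1cc(O)cc(/C=C/I)c1
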